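**Retrosynthetic overview**
1. C8 carbinol ⇒ C8 ketone + CH3 nucleophile from the convex face. The C3 ketone stays masked as the silyl enol ether that the annulation delivers.
2. C9–C11 bond ⇒ regiodefined Δ8(9)-lithium enolate + homofarnesyl iodide. The enolate ⇒ one-carbon ring enlargement of a cis-hydrindan-1-one, by 1,2-shift of quaternary C10 onto a CHBr carbenoid carbon that becomes C9.
3. cis-Hydrindanone ⇒ 2-methylcyclopent-2-enone + 3-silyloxy-4-methylpenta-1,3-diene, by an enantioselective double Michael annulation that sets C5 and C10.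
4. Homofarnesyl iodide ⇒ homoprenyl bromide, by two rounds of acetylide SN2, Zr-catalysed carboalumination/oxirane opening and iodination.
5. Ring order: the five-membered ring is bought, ring A is annulated onto it, and the five-membered ring is then enlarged to ring B.

Assumption: the SMILES is read literally. In terpenoid numbering (C3 ketone, C4 CMe2, C5 fusion CH, C8 carbinol, C9 chain-bearing CH, C10 fusion C–CH3; used throughout) it encodes 5S,8R,9R,10S. This is a cis-decalin with H-5, CH3-10, the C9 chain and CH3-8 on one face (β) and OH-8 and H-9 on the other (α). 4-Methylpent-1-en-3-one is taken as a catalogue compound.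

**Step 1**
Reactants: 1 5-bromo-2-methylpent-2-ene; 2 lithium acetylide–ethylenediamine complex
Product: 3 6-methylhept-5-en-1-yne
Conditions: DMSO, 0 °C to rt
Reagents that add atoms: none
Why: SN2 alkynylation of a primary homoallylic bromide in a dipolar aprotic solvent; no stereocentre is formed.

**Step 2**
Reactants: 3 6-methylhept-5-en-1-yne; 4 oxirane
Product: 7 (3E)-4,8-dimethylnona-3,7-dien-1-ol (homogeraniol), via alkenylalane 5 (not isolated), via lithium alanate 6 (not isolated)
Conditions: Me3Al, Cp2ZrCl2 (20 mol %), CH2Cl2, rt; strip volatiles; n-BuLi, hexane–THF, −78 to 0 °C; 4, −78 °C to rt; H2O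
Reagents that add atoms: trimethylaluminium C[Al](C)C
Why: Negishi Zr-catalysed carboalumination adds CH3 and Al syn with Al on the terminal carbon, which fixes the E trisubstituted alkene, and the more nucleophilic alanate opens oxirane with retention of alkene geometry.

**Step 3**
Reactants: 7 (3E)-4,8-dimethylnona-3,7-dien-1-ol
Product: 8 (6E)-9-iodo-2,6-dimethylnona-2,6-diene
Conditions: I2, PPh3, imidazole, CH2Cl2, 0 °C
Reagents that add atoms: iodine II
Why: Appel-type iodination of a primary alcohol by SN2 under near-neutral conditions leaves both alkenes untouched.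

**Step 4**
Reactants: 8 (6E)-9-iodo-2,6-dimethylnona-2,6-diene; 2 lithium acetylide–ethylenediamine complex
Product: 9 (5E)-6,10-dimethylundeca-5,9-dien-1-yne
Conditions: DMSO, rt
Reagents that add atoms: none
Why: SN2 alkynylation of a primary iodide as in step 1; the alkene geometry is not involved.

**Step 5**
Reactants: 9 (5E)-6,10-dimethylundeca-5,9-dien-1-yne; 4 oxirane
Product: 12 (3E,7E)-4,8,12-trimethyltrideca-3,7,11-trien-1-ol (homofarnesol), via alkenylalane 10 (not isolated), via lithium alanate 11 (not isolated)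
Conditions: Me3Al, Cp2ZrCl2 (20 mol %), CH2Cl2, rt; strip volatiles; n-BuLi, hexane–THF, −78 to 0 °C; 4, −78 °C to rt; H2O
Reagents that add atoms: trimethylaluminium C[Al](C)C
Why: A second Negishi carboalumination/alanate–epoxide opening sets the second E trisubstituted alkene by syn addition, and the isolated trisubstituted alkenes are inert to it.

**Step 6**
Reactants: 12 (3E,7E)-4,8,12-trimethyltrideca-3,7,11-trien-1-ol
Product: 13 (6E,10E)-13-iodo-2,6,10-trimethyltrideca-2,6,10-triene (homofarnesyl iodide)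
Conditions: I2, PPh3, imidazole, CH2Cl2, 0 °C
Reagents that add atoms: iodine II
Why: Appel-type iodination as in step 3.

**Step 7**
Reactants: 14 4-methylpent-1-en-3-one
Product: 15 tert-butyl(dimethyl)[(4-methylpenta-1,3-dien-3-yl)oxy]silane
Conditions: TBSOTf, Et3N, CH2Cl2, 0 °C
Reagents that add atoms: tert-butyldimethylsilyl triflate CC(C)(C)[Si](C)(C)OS(=O)(=O)C(F)(F)F
Why: Soft enolisation/O-silylation can remove only the isopropyl C–H, so one geometry-free tetrasubstituted enol silane (a 2-silyloxydiene) forms.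

**Step 8**
Reactants: 15 tert-butyl(dimethyl)[(4-methylpenta-1,3-dien-3-yl)oxy]silane; 16 2-methylcyclopent-2-en-1-one
Product: 18 (3aR,7aS)-5-[(tert-butyldimethylsilyl)oxy]-4,4,7a-trimethyl-2,3,3a,4,7,7a-hexahydro-1H-inden-1-one (cis-fused), via Michael adduct 17 (not isolated)
Conditions: confined BINOL-derived N-triflyl imidodiphosphorimidate (IDPi) acid (3 mol %), toluene, −40 °C
Reagents that add atoms: none
Why: Proposed new method: an enantioselective silylium-catalysed double Mukaiyama–Michael annulation (stepwise formal [4+2]), in which a trace of 15 is protodesilylated by the IDPi acid to a TBS+/IDPi− ion pair that O-silylates 16, the fully substituted enol-silane carbon of 15 adds to C3 of the enone inside the confined chiral anion (sets C5), and the cyclopentenyl silyl ether of 17 closes onto the re-activated vinyl ketone on the face that carries the tether, which forces the cis fusion (H-5 cis to CH3-10, sets C10) and leaves C3 masked as its silyl enol ether; the ionic path avoids the s-cis diene conformer that the inward methyl forbids; the closest known reaction types are the racemic strong-Lewis-acid (AlBr3/AlMe3 or Tf2NH) cycloadditions of hindered 2-silyloxydienes with 2-methylcycloalkenones and IDPi–silylium asymmetric Mukaiyama–Michael and Diels–Alder reactions of simple enoates; the catalyst antipode that gives (3aR,7aS) is picked in a test run.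

**Step 9**
Reactants: 18 the cis-hydrindanone
Product: 19 (1R,3aR,7aS)-1-(dibromomethyl)-5-[(tert-butyldimethylsilyl)oxy]-4,4,7a-trimethyl-2,3,3a,4,7,7a-hexahydro-1H-inden-1-ol
Conditions: CH2Br2, LDA (added last), THF, −78 °C; then H2O
Reagents that add atoms: dibromomethane BrCBr
Why: 1,2-Addition of the small, in situ generated dibromomethyllithium outruns enolisation and occurs from the convex β face, the TBS enol ether is inert, and the new carbinol centre is erased in step 10.

**Step 10**
Reactants: 19 the dibromomethyl carbinol; 13 homofarnesyl iodide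
Product: 22 (1R,4aS,8aS)-6-[(tert-butyldimethylsilyl)oxy]-5,5,8a-trimethyl-1-[(3E,7E)-4,8,12-trimethyltrideca-3,7,11-trien-1-yl]-3,4,4a,5,8,8a-hexahydronaphthalen-2(1H)-one, via oxido carbenoid 20 (not isolated), via lithium enolate 21 (not isolated)
Conditions: n-BuLi (2.1 equiv), THF, −78 to −20 °C; then DMPU, 13, −78 to 0 °C
Reagents that add atoms: none
Why: Nozaki–Yamamoto β-oxido carbenoid ring enlargement (semipinacol-type 1,2-shift) followed by enolate alkylation: in 20 the bulky C–Br bond takes the least crowded position, anti to the C8–C10 bond, so the more substituted and more electron-rich quaternary C10 migrates with retention (the expected preference of such carbenoids, opposite to diazoalkanes) and gives only the Δ8(9)-enolate 21, which 13 alkylates axially on the convex β face, anti to the pseudo-axial C1 and past only H-5, setting C9 (chain β, H α).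

**Step 11**
Reactants: 22 the ring-enlarged ketone
Product: 24 (4aS,5R,6R,8aS)-6-hydroxy-1,1,4a,6-tetramethyl-5-[(3E,7E)-4,8,12-trimethyltrideca-3,7,11-trien-1-yl]octahydronaphthalen-2(1H)-one (IN0671), via silyl enol ether carbinol 23 (not isolated)
Conditions: MeLi, CeCl3, THF, −78 °C; then AcOH, TBAF, 0 °C to rt
Reagents that add atoms: methyllithium [Li]C
Why: Imamoto organocerium 1,2-addition is non-basic so C9 is not epimerised, and in the preferred chair the axial C1 blocks the α face of C8, so CH3 enters equatorially from the convex β face (8β-CH3, 8α-OH), after which buffered fluoride unmasks the C3 ketone without harming the tertiary alcohol or the alkenes.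

**Compound list**
1 | 5-bromo-2-methylpent-2-ene | CC(C)=CCCBr | starting material
2 | lithium acetylide–ethylenediamine complex | [Li]C#C.NCCN | starting material
3 | 6-methylhept-5-en-1-yne | CC(C)=CCCC#C | intermediate
4 | oxirane | C1CO1 | starting material
5 | [(1E)-2,6-dimethylhepta-1,5-dien-1-yl]dimethylalane | C[Al](C)/C=C(C)/CCC=C(C)C | intermediate
6 | lithium butyl[(1E)-2,6-dimethylhepta-1,5-dien-1-yl]dimethylalanate | [Li+].CCCC[Al-](C)(C)/C=C(C)/CCC=C(C)C | intermediate
7 | (3E)-4,8-dimethylnona-3,7-dien-1-ol | CC(C)=CCC/C(C)=C/CCO | intermediate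
8 | (6E)-9-iodo-2,6-dimethylnona-2,6-diene | CC(C)=CCC/C(C)=C/CCI | intermediate
9 | (5E)-6,10-dimethylundeca-5,9-dien-1-yne | CC(C)=CCC/C(C)=C/CCC#C | intermediate
10 | dimethyl[(1E,5E)-2,6,10-trimethylundeca-1,5,9-trien-1-yl]alane | C[Al](C)/C=C(C)/CC/C=C(C)/CCC=C(C)C | intermediate
11 | lithium butyl(dimethyl)[(1E,5E)-2,6,10-trimethylundeca-1,5,9-trien-1-yl]alanate | [Li+].CCCC[Al-](C)(C)/C=C(C)/CC/C=C(C)/CCC=C(C)C | intermediate
12 | (3E,7E)-4,8,12-trimethyltrideca-3,7,11-trien-1-ol | CC(C)=CCC/C(C)=C/CC/C(C)=C/CCO | intermediate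
13 | (6E,10E)-13-iodo-2,6,10-trimethyltrideca-2,6,10-triene | CC(C)=CCC/C(C)=C/CC/C(C)=C/CCI | intermediate
14 | 4-methylpent-1-en-3-one | C=CC(=O)C(C)C | starting material
15 | tert-butyl(dimethyl)[(4-methylpenta-1,3-dien-3-yl)oxy]silane | C=CC(O[Si](C)(C)C(C)(C)C)=C(C)C | intermediate
16 | 2-methylcyclopent-2-en-1-one | CC1=CCCC1=O | starting material
17 | 4-[(1S)-3-[(tert-butyldimethylsilyl)oxy]-2-methylcyclopent-2-en-1-yl]-4-methylpent-1-en-3-one | C=CC(=O)C(C)(C)[C@H]1CCC(O[Si](C)(C)C(C)(C)C)=C1C | intermediate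
18 | (3aR,7aS)-5-[(tert-butyldimethylsilyl)oxy]-4,4,7a-trimethyl-2,3,3a,4,7,7a-hexahydro-1H-inden-1-one | O=C1[C@@]2(C)CC=C(O[Si](C)(C)C(C)(C)C)C(C)(C)[C@H]2CC1 | intermediate
19 | (1R,3aR,7aS)-1-(dibromomethyl)-5-[(tert-butyldimethylsilyl)oxy]-4,4,7a-trimethyl-2,3,3a,4,7,7a-hexahydro-1H-inden-1-ol | O[C@@]1(C(Br)Br)[C@@]2(C)CC=C(O[Si](C)(C)C(C)(C)C)C(C)(C)[C@H]2CC1 | intermediate
20 | dilithio β-oxido carbenoid of 19 (O–Li, C(H)(Br)Li) | [Li]O[C@@]1(C([Li])Br)[C@@]2(C)CC=C(O[Si](C)(C)C(C)(C)C)C(C)(C)[C@H]2CC1 | intermediate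
21 | lithium Δ8(9)-enolate of the ring-enlarged cis-decalin-8-one (C9 = CH) | [Li]OC1=C[C@@]2(C)CC=C(O[Si](C)(C)C(C)(C)C)C(C)(C)[C@H]2CC1 | intermediate
22 | (1R,4aS,8aS)-6-[(tert-butyldimethylsilyl)oxy]-5,5,8a-trimethyl-1-[(3E,7E)-4,8,12-trimethyltrideca-3,7,11-trien-1-yl]-3,4,4a,5,8,8a-hexahydronaphthalen-2(1H)-one | CC(C)=CCC/C(C)=C/CC/C(C)=C/CC[C@@H]1[C@@]2(C)CC=C(O[Si](C)(C)C(C)(C)C)C(C)(C)[C@H]2CCC1=O | intermediate
23 | (1R,2R,4aS,8aS)-6-[(tert-butyldimethylsilyl)oxy]-2,5,5,8a-tetramethyl-1-[(3E,7E)-4,8,12-trimethyltrideca-3,7,11-trien-1-yl]-1,2,3,4,4a,5,8,8a-octahydronaphthalen-2-ol | CC(C)=CCC/C(C)=C/CC/C(C)=C/CC[C@@H]1[C@@]2(C)CC=C(O[Si](C)(C)C(C)(C)C)C(C)(C)[C@H]2CC[C@@]1(C)O | intermediate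
24 | (4aS,5R,6R,8aS)-6-hydroxy-1,1,4a,6-tetramethyl-5-[(3E,7E)-4,8,12-trimethyltrideca-3,7,11-trien-1-yl]octahydronaphthalen-2(1H)-one (IN0671) | CC(C)=CCC/C(C)=C/CC/C(C)=C/CC[C@@H]1[C@@]2(C)CCC(=O)C(C)(C)[C@H]2CC[C@@]1(C)O | target

**Step count**
Total: 11 steps. Longest linear sequence: 8 steps (steps 1–6, 10, 11).

**Three steps most likely to fail**

Step 8 (the proposed new step). The hindered partners may react too slowly, the reaction may stop at 17, or the ee may be low.
The fallback sets out from 15 and 16 and comes back at 18. The known mixed Lewis acid AlBr3/AlMe3 (toluene–CH2Cl2, about −5 °C) gives the racemic cis-hydrindanone F1. This is then resolved by the sulfoximine method. Lithiated (S)-N,S-dimethyl-S-phenylsulfoximine adds to the ketone from the convex face. It gives the β-hydroxysulfoximine of the (3aR,7aS)-ketone F2 and the β-hydroxysulfoximine of the (3aS,7aR)-ketone F3, which are separated on silica. Heating F2 in toluene reverses the addition and returns enantiopure 18.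

Step 10. Three things can go wrong: C7 may migrate instead of C10, the hindered enolate may be alkylated only slowly by an unactivated iodide, and proton transfer may scramble the enolate.
The fallback sets out from 13 and 18 and comes back at 22. It carries the chain in on the carbenoid carbon, so no enolate alkylation is needed.
- Dibromomethyllithium is alkylated by 13 to give (6E,10E)-14,14-dibromo-2,6,10-trimethyltetradeca-2,6,10-triene F4.
- LDA at −90 °C converts it into the 1,1-dibromoalkyllithium F5, which adds to 18 to give the dibromoalkyl carbinol F6.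
- n-BuLi (2 equiv) gives the chain-bearing oxido carbenoid F7, which undergoes the same 1,2-shift to the chain-bearing lithium enolate F8.
- Protonation gives 22 together with the C9 epimer of the ketone F9. F9 is equilibrated with DBU, separated and recycled. In this fallback C9 is set by equilibration and separation, not kinetically.

Step 11. The methyl group may enter from the α face, or the hindered ketone may simply enolise.
The fallback sets out from 22 and comes back at 23. Dimethylsulfoxonium methylide adds reversibly and places its CH2 in the less crowded equatorial β position, which gives the spiro-oxirane (CH2 β, O α) F10. LiEt3BH opens F10 at the CH2 terminus to give 23, which is desilylated as in step 11.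

**Further compounds**
F1 | step 8 | (±)-cis-5-[(tert-butyldimethylsilyl)oxy]-4,4,7a-trimethyl-2,3,3a,4,7,7a-hexahydro-1H-inden-1-one (1:1 mixture of enantiomers) | O=C1[C@@]2(C)CC=C(O[Si](C)(C)C(C)(C)C)C(C)(C)[C@H]2CC1.O=C1[C@]2(C)CC=C(O[Si](C)(C)C(C)(C)C)C(C)(C)[C@@H]2CC1
F2 | step 8 | (1R,3aR,7aS)-5-[(tert-butyldimethylsilyl)oxy]-4,4,7a-trimethyl-1-{[(S)-N-methyl-S-phenylsulfonimidoyl]methyl}-2,3,3a,4,7,7a-hexahydro-1H-inden-1-ol | O[C@@]1(C[S@@](=O)(=NC)c3ccccc3)[C@@]2(C)CC=C(O[Si](C)(C)C(C)(C)C)C(C)(C)[C@H]2CC1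
F3 | step 8 | (1S,3aS,7aR)-5-[(tert-butyldimethylsilyl)oxy]-4,4,7a-trimethyl-1-{[(S)-N-methyl-S-phenylsulfonimidoyl]methyl}-2,3,3a,4,7,7a-hexahydro-1H-inden-1-ol | O[C@]1(C[S@@](=O)(=NC)c3ccccc3)[C@]2(C)CC=C(O[Si](C)(C)C(C)(C)C)C(C)(C)[C@@H]2CC1
F4 | step 10 | (6E,10E)-14,14-dibromo-2,6,10-trimethyltetradeca-2,6,10-triene | CC(C)=CCC/C(C)=C/CC/C(C)=C/CCC(Br)Br
F5 | step 10 | [(4E,8E)-1,1-dibromo-5,9,13-trimethyltetradeca-4,8,12-trien-1-yl]lithium | CC(C)=CCC/C(C)=C/CC/C(C)=C/CCC([Li])(Br)Br
F6 | step 10 | (1R,3aR,7aS)-1-[(4E,8E)-1,1-dibromo-5,9,13-trimethyltetradeca-4,8,12-trien-1-yl]-5-[(tert-butyldimethylsilyl)oxy]-4,4,7a-trimethyl-2,3,3a,4,7,7a-hexahydro-1H-inden-1-ol | O[C@@]1(C(Br)(Br)CC/C=C(C)/CC/C=C(C)/CCC=C(C)C)[C@@]2(C)CC=C(O[Si](C)(C)C(C)(C)C)C(C)(C)[C@H]2CC1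
F7 | step 10 | dilithio β-oxido carbenoid of F6 (O–Li, C(Br)(Li)-chain) | [Li]O[C@@]1(C([Li])(Br)CC/C=C(C)/CC/C=C(C)/CCC=C(C)C)[C@@]2(C)CC=C(O[Si](C)(C)C(C)(C)C)C(C)(C)[C@H]2CC1
F8 | step 10 | lithium Δ8(9)-enolate of 22 (chain on C9) | [Li]OC1=C(CC/C=C(C)/CC/C=C(C)/CCC=C(C)C)[C@@]2(C)CC=C(O[Si](C)(C)C(C)(C)C)C(C)(C)[C@H]2CC1
F9 | step 10 | (1S,4aS,8aS)-6-[(tert-butyldimethylsilyl)oxy]-5,5,8a-trimethyl-1-[(3E,7E)-4,8,12-trimethyltrideca-3,7,11-trien-1-yl]-3,4,4a,5,8,8a-hexahydronaphthalen-2(1H)-one (C9 epimer of 22) | CC(C)=CCC/C(C)=C/CC/C(C)=C/CC[C@H]1[C@@]2(C)CC=C(O[Si](C)(C)C(C)(C)C)C(C)(C)[C@H]2CCC1=O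
F10 | step 11 | spiro-oxirane at C8 of 22 (CH2 β, O α; silyl enol ether retained) | CC(C)=CCC/C(C)=C/CC/C(C)=C/CC[C@@H]1[C@@]2(C)CC=C(O[Si](C)(C)C(C)(C)C)C(C)(C)[C@H]2CC[C@]13CO3
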